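I choose to follow the catalyst rather than the substrate: 14 mM of it stands against 0.29 M of substrate, so a change in where the catalyst sits shows as a change of rate.

the same everywhere: substrate 0.29 M; free catalyst 14 mM
- Thursday's: added ligand 23 mM; run made earlier
- Tuesday's: added ligand 130 mM; run made earlier
- Monday's: added ligand 560 mM; run made earlier
- north-east: added ligand 30 mM; time 5.0 h
- south-east: added ligand 60 mM; time 5.0 h
- north-west: added ligand 120 mM; time 5.0 h
- north: added ligand 250 mM; time 5.0 h
- south: added ligand 500 mM; time 5.0 h

| run | time / h | product / % |
|---|---|---|
| Thursday's | 0.667 | 5.3 |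
| Thursday's | 1.33 | 11.2 |
| Thursday's | 2.00 | 16.1 |
| Thursday's | 3.00 | 23.4 |
| Thursday's | 4.00 | 30.3 |
| Tuesday's | 0.250 | 1.3 |
| Tuesday's | 0.500 | 3.2 |
| Tuesday's | 1.00 | 6.1 |
| Tuesday's | 2.00 | 12.7 |
| Tuesday's | 4.00 | 21.9 |
| Monday's | 0.667 | 2.2 |
| Monday's | 1.33 | 2.9 |
| Monday's | 2.00 | 5.5 |
| Monday's | 3.00 | 7.5 |
| Monday's | 4.00 | 9.5 |

(readings scatter by 0.5 percentage points)

- "hardly changes" means that all values lie within two and a half points (for a concentration: within two and a half percent of the largest)

* amount of product at the end, in percent of the substrate charged for north-east, south-east, north-west, north, south, in this order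
* how that number moves from the first to the last of them (rises, then falls / falls all the way / hardly changes / rises all the way / falls, then rises)

I read the flask as a ladder, fastest rung first. The first rung is the sharing of catalyst with ligand. Tuesday's run has a pseudo-first-order constant k of 0.0618 /h from its reading at 4.00 h. That constant gives 1.53% at 0.250 h, and the reading there is 1.3%, so I see no lag beyond the scatter.

The second rung is the substrate. Thursday's run reads k = 0.0902 /h and Monday's 0.0250 /h, which means substrate half-lives of 7.68 h and 27.7 h, both longer than the asked 5.0 h.

The third rung is catalyst loss. Thursday's k is 0.0878 /h at 2.00 h and 0.0902 /h at 4.00 h, so no decline shows in the readings. Thursday's flask therefore looks like a steady share of working catalyst acting on slowly falling substrate.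

My balance, with no loss showing in the readings, takes the catalyst charged as working catalyst plus catalyst held by ligand. The working share is then c*/(c* + c(added ligand)), and I take k to follow that share. Here c* is the half-share concentration, the c(added ligand) at which working catalyst and held catalyst stand equal. Thursday's and Monday's runs read it as 182 mM, with a ligand-free k of 0.102 /h.

Tuesday's run, not used for this, should then read 21.1% at 4.00 h, and it reads 21.9%. At 5.0 h I commit to 35.4%, 31.8%, 26.4%, 19.3% and 12.7%, in the order asked.

The forecast gives 35.3%, 32%, 27.4%, 20.2% and 12.9%, falls all the way: “Product falls steadily with increasing ligand”.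

The flasks give 35.2%, 32.0%, 27.0%, 20.1% and 13.4%, so the row falls all the way.

    substrate + free catalyst → catalyst intermediate (k = 0.00200 /M/s)
    catalyst intermediate → free catalyst + product (k = 0.0440 /s)
    catalyst intermediate → spent catalyst (k = 4.30 × 10⁻⁵ /s)
    free catalyst + added ligand ⇌ idle complex (K = 5.20 /M, k = 0.0110 /M/s)

In north-east, the rate at which catalyst intermediate is made over the rate at which it is used up stands at 0.999 at 2.22 h and 0.999 at 5.00 h, and the idle complex holds 12.6% of the catalyst charged at 1.50 h and 12.6% at 5.00 h. My working share for north-east is 85.9% beside 85.9% of the catalyst charged standing as free catalyst at 5.00 h, and for south it is 26.7% beside 28.0% at 5.00 h.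

Readings and results are calculated for an exercise, and the scatter is random.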